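## Retrosynthetic overview

1. The target comes from its dimethyl ester by hydrolysis; the 8(17)-methylene comes from a primary allylic acetate (palladium/formate hydrogenolysis) and the 2β-hydroxyl from hydride reduction of a C2 ketone.
2. The C2 ketone comes from a ring A 2-en-1-one by reductive 1,3-transposition and hydroboration–oxidation; the C10 methyl is put in by enolate methylation next to that C1 ketone.
3. Key step: ring B is closed by a catalytic enantioselective Diels–Alder reaction that desymmetrises an achiral 4-methyl-4-(methoxycarbonyl)cyclohexa-2,5-dienone (ring A); it sets C4, C5 and C9 at once.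
4. The dienone comes from methyl benzoate (Birch reductive methylation, allylic oxidation); the diene comes from methyl geranate (ozonolysis, Baylis–Hillman/acetate transposition with acrolein, Wittig).
5. Ring order: ring A from the arene first, then ring B by cycloaddition.

Assumption: the SMILES is read literally as (2S,4R,5S,9R,10R) in labdane numbering, i.e. an A/B-cis labdane (5β-H, 9β-H, side chain 9α, 4β-methyl, 4α-carboxyl, 2β-OH; β = face of the C10 methyl), and the (R)-configured catalyst of step 6 is assumed to select the enone unit drawn (otherwise its mirror image is used).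

## Route

Step 1
Reactants: 1 methyl benzoate
Product: 2 methyl 1-methylcyclohexa-2,5-diene-1-carboxylate
Conditions: Li (2.2 equiv), NH3(l)/THF, t-BuOH (1.0 equiv), −78 °C; then MeI, −78 °C → rt
Reagents that add atoms: iodomethane, CI
Why: Birch reductive alkylation: two-electron reduction of the benzoate, protonation at the para carbon and C-methylation of the ester enolate give the 1,4-diene and break the aromaticity; C4 is still prochiral, so no stereocenter is formed.

Step 2
Reactants: 2 methyl 1-methylcyclohexa-2,5-diene-1-carboxylate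
Product: 3 methyl 1-methyl-4-oxocyclohexa-2,5-diene-1-carboxylate
Conditions: t-BuOOH (70% aq., 5 equiv), Rh2(C6H10NO)4 [dirhodium tetrakis(caprolactamate), 1 mol %], K2CO3, CH2Cl2, rt
Reagents that add atoms: tert-butyl hydroperoxide, CC(C)(C)OO
Why: Allylic C–H oxidation of the doubly allylic CH2 by the tert-butylperoxyl radical gives the cross-conjugated dienone, which is mirror-symmetric and has no stereocenter.

Step 3
Reactants: 4 methyl geranate
Product: 5 methyl (2E)-3-methyl-6-oxohex-2-enoate
Conditions: O3 (1 equiv), CH2Cl2/MeOH, −78 °C; then Me2S, −78 °C → rt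
Reagents that add atoms: ozone, [O-][O+]=O
Why: Ozonolysis with reductive work-up; ozone attacks the electron-rich 6,7-alkene much faster than the ester-conjugated 2,3-alkene, whose E geometry is carried unchanged to the target.

Step 4
Reactants: 5 methyl (2E)-3-methyl-6-oxohex-2-enoate; 6 acrolein
Product: 9 methyl (2E,6E)-7-(acetoxymethyl)-3-methyl-8-oxoocta-2,6-dienoate, via Baylis–Hillman alcohol 7 (not isolated), via secondary acetate 8 (not isolated)
Conditions: 6 (3 equiv), DABCO (1 equiv), THF, rt; then Ac2O, pyridine, 0 °C; then 40 °C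
Reagents that add atoms: acetic anhydride, CC(=O)OC(C)=O
Why: Morita–Baylis–Hillman reaction, acetylation and DABCO-mediated SN2′–SN2′ allylic transposition to the conjugated primary acetate; the trisubstituted enal equilibrates to the E isomer (chain trans to CHO) and the carbinol stereocenter of 7 and 8 is lost.

Step 5
Reactants: 9 methyl (2E,6E)-7-(acetoxymethyl)-3-methyl-8-oxoocta-2,6-dienoate
Product: 10 methyl (2E,6Z)-7-(acetoxymethyl)-3-methylnona-2,6,8-trienoate
Conditions: Ph3PCH3Br, KN(SiMe3)2, THF, 0 °C; then 9, −78 → 0 °C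
Reagents that add atoms: methyltriphenylphosphonium bromide, C[P+](c1ccccc1)(c1ccccc1)c1ccccc1.[Br-]
Why: Wittig methylenation of the aldehyde leaves the trisubstituted alkene untouched, so the chain sits trans to the new vinyl group, the reactive "outside" position of the diene.

Step 6
Reactants: 3 methyl 1-methyl-4-oxocyclohexa-2,5-diene-1-carboxylate; 10 methyl (2E,6Z)-7-(acetoxymethyl)-3-methylnona-2,6,8-trienoate
Product: 11 dimethyl 17-acetoxy-1-oxo-20-nor-5β,9β,10β-labda-2,7,13E-triene-15,18-dioate
Conditions: (R)-o-tolyl-oxazaborolidine (from diphenylprolinol)·HNTf2 (20 mol %), CH2Cl2, −78 → −20 °C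
Reagents that add atoms: none
Why: Proposed new method: the chiral oxazaborolidinium Lewis acid should bind the dienone carbonyl and activate one of the two enantiotopic enone units for an endo [4+2] cycloaddition (desymmetrisation), in which the unsubstituted diene terminus bonds to the hindered β-carbon C5, the diene approaches the face of the flat ester (anti to the C4 methyl) and the endo transition state places the side chain cis to C1, so C4, C5 and C9 are set together with a cis ring fusion; the closest known type is the oxazaborolidinium-catalysed Diels–Alder reaction of 2-cyclohexenones and the desymmetrising Diels–Alder reaction of quinone monoketals.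

Step 7
Reactants: 11 dimethyl 17-acetoxy-1-oxo-20-nor-5β,9β,10β-labda-2,7,13E-triene-15,18-dioate
Product: 12 dimethyl 17-acetoxy-1-oxo-5β,9β-labda-2,7,13E-triene-15,18-dioate
Conditions: KN(SiMe3)2 (1.05 equiv), THF, −78 °C; then MeI, −78 → −20 °C
Reagents that add atoms: iodomethane, CI
Why: Enolate alkylation: C10–H is the only enolisable α-position, and MeI attacks the dienolate on the convex β face, anti to both the C9 side chain and C6, which keeps the cis fusion and puts the C10 methyl trans to the side chain.

Step 8
Reactants: 12 dimethyl 17-acetoxy-1-oxo-5β,9β-labda-2,7,13E-triene-15,18-dioate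
Product: 14 dimethyl 17-acetoxy-5β,9β-labda-1,7,13E-triene-15,18-dioate, via tosylhydrazone 13 (not isolated)
Conditions: TsNHNH2, EtOH, 70 °C; then catecholborane, CHCl3, 0 °C; then NaOAc·3H2O, 60 °C
Reagents that add atoms: none
Why: Kabalka reductive 1,3-transposition: hydride reduction of the enone tosylhydrazone, loss of sulfinate and retro-ene loss of N2 delete the C1 oxygen and move the alkene to C1=C2; no stereocenter is created.

Step 9
Reactants: 14 dimethyl 17-acetoxy-5β,9β-labda-1,7,13E-triene-15,18-dioate
Product: 16 dimethyl 17-acetoxy-2-oxo-5β,9β-labda-7,13E-diene-15,18-dioate, via organoborane 15 (not isolated)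
Conditions: Sia2BH (from BH3·SMe2 and 2-methylbut-2-ene), THF, 0 °C → rt; then NMO, (n-Pr4N)RuO4 (10 mol %), 4 Å MS, CH2Cl2, rt
Reagents that add atoms: N-methylmorpholine N-oxide, C[N+]1([O-])CCOCC1
Why: Hydroboration–oxidation: the bulky dialkylborane adds only to the cis-disubstituted ring A alkene (trisubstituted and ester-conjugated alkenes are inert to it) with boron at C2, away from the quaternary C10, and the C–B bond is oxidised straight to the ketone, so the C2 configuration of 15 does not matter.

Step 10
Reactants: 16 dimethyl 17-acetoxy-2-oxo-5β,9β-labda-7,13E-diene-15,18-dioate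
Product: 17 dimethyl 17-acetoxy-2β-hydroxy-5β,9β-labda-7,13E-diene-15,18-dioate
Conditions: NaBH4, MeOH, −20 °C
Reagents that add atoms: none
Why: Hydride reduction under steric approach control: in the ring conformation that keeps the C9 side chain equatorial on ring B, the C4 and C10 methyls are syn-axial on the β face on either side of C2, so hydride enters from the α (equatorial) side and gives the axial 2β-alcohol, as with 3,3,5,5-tetramethylcyclohexanone.

Step 11
Reactants: 17 dimethyl 17-acetoxy-2β-hydroxy-5β,9β-labda-7,13E-diene-15,18-dioate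
Product: 18 dimethyl 2β-hydroxy-5β,9β-labda-8(17),13E-diene-15,18-dioate
Conditions: Pd(OAc)2 (5 mol %), n-Bu3P (10 mol %), HCO2NH4, 1,4-dioxane, 100 °C
Reagents that add atoms: none
Why: Tsuji hydrogenolysis: zerovalent palladium ionises the allylic acetate and the formate-derived hydride is delivered to the more substituted allyl terminus (C7), giving the exocyclic alkene; C9 lies outside the allyl unit and keeps its configuration.

Step 12
Reactants: 18 dimethyl 2β-hydroxy-5β,9β-labda-8(17),13E-diene-15,18-dioate
Product: 19 2β-hydroxy-5β,9β-labda-8(17),13E-diene-15,18-dioic acid (target)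
Conditions: KOt-Bu (8 equiv), H2O (3 equiv), THF/DMSO, 25 → 50 °C; then 1 M HCl
Reagents that add atoms: water, O
Why: Ester hydrolysis with Gassman's "anhydrous hydroxide" cleaves both the unhindered enoate and the hindered tertiary ester without touching the alkenes or any stereocenter.

## Compound list

1 | methyl benzoate | COC(=O)c1ccccc1 | starting material
2 | methyl 1-methylcyclohexa-2,5-diene-1-carboxylate | COC(=O)C1(C)C=CCC=C1 | intermediate
3 | methyl 1-methyl-4-oxocyclohexa-2,5-diene-1-carboxylate | COC(=O)C1(C)C=CC(=O)C=C1 | intermediate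
4 | methyl geranate, methyl (2E)-3,7-dimethylocta-2,6-dienoate | CC(C)=CCC/C(C)=C/C(=O)OC | starting material
5 | methyl (2E)-3-methyl-6-oxohex-2-enoate | O=CCC/C(C)=C/C(=O)OC | intermediate
6 | acrolein | C=CC=O | starting material
7 | methyl (2E)-7-formyl-6-hydroxy-3-methylocta-2,7-dienoate (racemic, not isolated) | C=C(C=O)C(O)CC/C(C)=C/C(=O)OC | intermediate
8 | methyl (2E)-6-acetoxy-7-formyl-3-methylocta-2,7-dienoate (racemic, not isolated) | C=C(C=O)C(OC(C)=O)CC/C(C)=C/C(=O)OC | intermediate
9 | methyl (2E,6E)-7-(acetoxymethyl)-3-methyl-8-oxoocta-2,6-dienoate | O=C/C(COC(C)=O)=C/CC/C(C)=C/C(=O)OC | intermediate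
10 | methyl (2E,6Z)-7-(acetoxymethyl)-3-methylnona-2,6,8-trienoate | C=C/C(COC(C)=O)=C/CC/C(C)=C/C(=O)OC | intermediate
11 | cis-fused Diels–Alder adduct: dimethyl 17-acetoxy-1-oxo-20-nor-5β,9β,10β-labda-2,7,13E-triene-15,18-dioate (4β-Me, 4α-CO2Me, side chain 9α) | CC(=O)OCC1=CC[C@H]2[C@H](C(=O)C=C[C@@]2(C)C(=O)OC)[C@@H]1CC/C(C)=C/C(=O)OC | intermediate
12 | dimethyl 17-acetoxy-1-oxo-5β,9β-labda-2,7,13E-triene-15,18-dioate (10β-Me) | CC(=O)OCC1=CC[C@H]2[C@](C)(C(=O)C=C[C@@]2(C)C(=O)OC)[C@@H]1CC/C(C)=C/C(=O)OC | intermediate
13 | C1 tosylhydrazone of 12 (not isolated) | CC(=O)OCC1=CC[C@H]2[C@](C)(C(=NNS(=O)(=O)c3ccc(C)cc3)C=C[C@@]2(C)C(=O)OC)[C@@H]1CC/C(C)=C/C(=O)OC | intermediate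
14 | dimethyl 17-acetoxy-5β,9β-labda-1,7,13E-triene-15,18-dioate | CC(=O)OCC1=CC[C@H]2[C@](C)(C=CC[C@@]2(C)C(=O)OC)[C@@H]1CC/C(C)=C/C(=O)OC | intermediate
15 | 2-(disiamylboryl) adduct of 14 (C2 configuration not defined, not isolated) | CC(=O)OCC1=CC[C@H]2[C@](C)(CC(B(C(C)C(C)C)C(C)C(C)C)C[C@@]2(C)C(=O)OC)[C@@H]1CC/C(C)=C/C(=O)OC | intermediate
16 | dimethyl 17-acetoxy-2-oxo-5β,9β-labda-7,13E-diene-15,18-dioate | CC(=O)OCC1=CC[C@H]2[C@](C)(CC(=O)C[C@@]2(C)C(=O)OC)[C@@H]1CC/C(C)=C/C(=O)OC | intermediate
17 | dimethyl 17-acetoxy-2β-hydroxy-5β,9β-labda-7,13E-diene-15,18-dioate | CC(=O)OCC1=CC[C@H]2[C@](C)(C[C@H](O)C[C@@]2(C)C(=O)OC)[C@@H]1CC/C(C)=C/C(=O)OC | intermediate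
18 | dimethyl 2β-hydroxy-5β,9β-labda-8(17),13E-diene-15,18-dioate | C=C1CC[C@H]2[C@](C)(C[C@H](O)C[C@@]2(C)C(=O)OC)[C@@H]1CC/C(C)=C/C(=O)OC | intermediate
19 | (2S,4R,5S,9R,10R)-2-hydroxylabda-8(17),13E-diene-15,18-dioic acid (2β-OH, 5β-H, 9β-H) | C=C1CC[C@H]2[C@](C)(C[C@H](O)C[C@@]2(C)C(=O)O)[C@@H]1CC/C(C)=C/C(=O)O | target

## Step count and weak points

Total steps: 12. Longest linear sequence: 10 steps (4 → 5 → 9 → 10 → 11 → 12 → 14 → 16 → 17 → 18 → 19).

Three steps most likely to fail:

**Step 6 (desymmetrising Diels–Alder).** It is unprecedented in this exact form. The 2-acetoxymethyl group of the diene opposes the regiochemical preference of the 1-alkyl terminus, the facial preference (ester face over methyl face) may be modest, and the strong Lewis acid could trigger a dienone–phenol rearrangement of 3 or ionise the allylic acetate. Fallback: set out from 3 and 10 and run the cycloaddition with achiral EtAlCl2 (CH2Cl2, −40 °C), which gives racemic 11. Carry the racemate through steps 7–12 unchanged and resolve the racemic diacid by crystallisation of the bis(1-phenylethylammonium) salt F1, using the amine of the enantiomeric series that gives the less soluble salt with 19; acidification comes back to the route at 19.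

**Step 9 (chemoselective hydroboration).** The ring A alkene is flanked by a quaternary carbon and may react too slowly with disiamylborane, while less hindered boranes would also attack the ring B alkene. Fallback: set out from 14 and use rhodium-catalysed hydroboration (catecholborane, RhCl(PPh3)3, THF, then NaBO3·4H2O), which leaves trisubstituted alkenes alone, to obtain the C2 alcohol mixture F2. Oxidation with Dess–Martin periodinane comes back to the route at 16.

**Step 10 (C2 configuration).** The outcome depends on which ring conformation reacts; if the other one dominates, hydride gives the 2α-alcohol. Fallback: set out from 16; if reduction gives the 2α-alcohol F3, invert it by Mitsunobu reaction (4-nitrobenzoic acid, PPh3, DIAD) to the 2β-(4-nitrobenzoate) F4. Take this through the conditions of step 11 to the 8(17)-methylene nitrobenzoate F5, and the hydrolysis of step 12 then removes the nitrobenzoate as well and comes back to the route at 19.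

## Further compounds

F1 | step 6 | bis(1-phenylethylammonium) salt of 19 (enantiopure amine, drawn without its configuration) | C=C1CC[C@H]2[C@](C)(C[C@H](O)C[C@@]2(C)C(=O)[O-])[C@@H]1CC/C(C)=C/C(=O)[O-].CC([NH3+])c1ccccc1.CC([NH3+])c1ccccc1
F2 | step 9 | dimethyl 17-acetoxy-2-hydroxy-5β,9β-labda-7,13E-diene-15,18-dioate (C2 epimers) | CC(=O)OCC1=CC[C@H]2[C@](C)(CC(O)C[C@@]2(C)C(=O)OC)[C@@H]1CC/C(C)=C/C(=O)OC
F3 | step 10 | dimethyl 17-acetoxy-2α-hydroxy-5β,9β-labda-7,13E-diene-15,18-dioate | CC(=O)OCC1=CC[C@H]2[C@](C)(C[C@@H](O)C[C@@]2(C)C(=O)OC)[C@@H]1CC/C(C)=C/C(=O)OC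
F4 | step 10 | dimethyl 17-acetoxy-2β-(4-nitrobenzoyloxy)-5β,9β-labda-7,13E-diene-15,18-dioate | CC(=O)OCC1=CC[C@H]2[C@](C)(C[C@H](OC(=O)c3ccc(cc3)[N+](=O)[O-])C[C@@]2(C)C(=O)OC)[C@@H]1CC/C(C)=C/C(=O)OC
F5 | step 10 | dimethyl 2β-(4-nitrobenzoyloxy)-5β,9β-labda-8(17),13E-diene-15,18-dioate | C=C1CC[C@H]2[C@](C)(C[C@H](OC(=O)c3ccc(cc3)[N+](=O)[O-])C[C@@]2(C)C(=O)OC)[C@@H]1CC/C(C)=C/C(=O)OC
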